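## The problem

The target (20) is a para-terphenyl whose central benzene ring is substituted at every position. C1 carries an (R)-3-acetoxybutanoyloxy group, C4 a benzoyloxy group, C2 and C5 free hydroxyls, and C3 and C6 the two 4-hydroxyphenyl rings. A synthesis must build this hexasubstituted ring with two para aryl–aryl bonds and four C–O bonds. It must then tell the central oxygens apart twice: the acylated 1,4-pair from the free 2,5-pair, and O1 from O4 within a core that is centrosymmetric. The only stereocenter, C3' of the butanoate chain (R), is remote from the ring; the core cannot control it, so it is best bought and then only guarded against erosion. The fragile elements are the two aryl esters next to free phenols (base invites acyl migration and hydrolysis), the β-acetoxy ester (base invites elimination to the crotonate), and the electron-rich central ring, which reoxidizes in air at the hydroquinone level. The last operations must therefore be neutral and the acetoxybutanoate should arrive late. The enabling feature appears when the central ring is written as its quinone: C1(=O)–C2(O)=C3(aryl)–C4(=O) is the skeleton of an aryl-substituted squaric acid derivative and C5(O)–C6(aryl) is an aryl ynol ether. The ring thus divides into a four-carbon and a two-carbon piece that already hold all six substituents, with the 1,4-oxygens as carbonyls and so distinct from the 2,5-oxygens.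

## Retrosynthesis

**20 to 19.** The four phenolic O–H bonds are uncovered last, by cutting four O–benzyl bonds. Benzyl is preferred to silyl or acetal groups because its removal needs neither fluoride nor acid nor base, all of which would move an acyl group onto a neighbouring phenoxide. Precursor 19 has no free phenol, so its esters cannot migrate. The forward step must be a hydrogenolysis that leaves two aryl esters and an alkyl acetate alone.

**19 to 16 and 18.** The ester bond between O1 and C1' is cut next, so that the elimination-prone β-acetoxy acyl group is the last piece attached. Acid 18 is one acetylation away from (R)-3-hydroxybutanoic acid 17, which supplies the stereocenter; no stereocenter is made in the synthesis. The forward step must acylate a phenol flanked by a benzyloxy group and an aryl ring without losing acetate.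

**16 to 15 to 14.** Cutting the benzoate at O4 leads to hydroquinone 15. Its two hydroxyls are equivalent by the inversion centre, so monoacylation can give only one monoester; the sole demand is to stop after one acylation. Hydroquinone 15 comes from quinone 14 by reduction. In 14 the 1,4-oxygens are carbonyls and the 2,5-oxygens are benzyl ethers, which is how the two pairs are told apart without a selective protection.

**14 to 12.** The benzyl ether at O5 is traced back to a silyl ether, because that oxygen enters as part of a silyl ynol ether. Exchanging silicon for benzyl makes all four protecting groups identical. Carrying the silyl group further would differentiate O4 from O1 sterically, but it would invite silyl migration to the adjacent oxygen and require a fluoride step beside aryl esters.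

**12 to 6 and 10 (key cut).** Bonds C4–C5 and C6–C1 of the quinone are cut. This gives cyclobutenedione 6 (C1–C4 with the C2 benzyloxy and C3 aryl groups) and siloxyalkyne 10 (C5 with its oxygen, C6 with its aryl group). Other [4+2] divisions of the ring give the same two types of partner, and a [3+3] division gives up the difference between the two oxygen pairs. Both partners are stable and far simpler than 12, which has a fully substituted ring. The forward reaction asks a monovalent cobalt phosphine complex to insert into the acyl–acyl bond of 6 (maleoylcobalt complex 11) and to take up 10 head to tail.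

**6 to 2 and 3; 2 to 1.** The aryl–C3 bond is cut to dibenzyl squarate 2 and the aryllithium 4 derived from bromide 3; adduct 5 loses benzyl alcohol on acid treatment. Squarate 2 is the benzyl ester of squaric acid 1. Benzyl is chosen here so that the C2 oxygen is already protected in its final form.

**10 to 7.** The alkyne is cut between C6 and the aryl ipso carbon by a one-carbon homologation of ethyl ester 7. The ester carbonyl carbon becomes the oxygen-bearing alkyne carbon through dibromoenolate 8 and ynolate 9, and O-silylation with a triisopropylsilyl group gives 10 in one flask.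

## Roads not taken

**Alternative 1:** The cut is the ester bond between O1 and C1' together with the C2'–C3' bond of the side chain. Phenol 16 would be acylated by the ketene A2, (R)-3-acetoxybut-1-en-1-one, released by Wolff rearrangement of the diazoketone A1, (R)-3-acetoxy-1-diazobutan-2-one. On irradiation A1 loses nitrogen, the acetoxy-bearing carbon migrates with retention, and the free hydroxyl captures the ketene to give A3, which is the same compound as 19.
- Merits: the ketene is small and very electrophilic, which suits a hindered phenol, and the medium is neutral, so base-induced loss of acetate cannot occur. In this one respect the road is better than a carbodiimide coupling.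
- Weak points: the cut concerns only the last ester and leaves the construction of the hexasubstituted ring unsolved. A1 must come from the less common (R)-lactic series through a diazoalkane acylation. A hindered phenol competes poorly with adventitious water and ketene dimerization at photolysis concentrations. The aryl benzoate already present is itself photolabile (photo-Fries rearrangement).
- Comparison: against the neutrality of the ketene the chosen plan sets acid 18, one step from the chiral pool and coupled without light or diazo chemistry, and a fallback that removes the leaving-group problem altogether.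

**Alternative 2:** The cut is C2–C3 and C5–C6, dividing the central ring into two identical three-carbon units, the arylpyruvate ester A4, methyl 3-(4-benzyloxyphenyl)-2-oxopropanoate. Under a hydride base two molecules would condense head to tail, each benzylic carbon being acylated by the ester carbonyl of the other. The cyclic tetraketone would tautomerize to the dihydroxyquinone A5, 2,5-dihydroxy-3,6-bis(4-benzyloxyphenyl)-1,4-benzoquinone.
- Merits: it is the shortest conceivable access to the symmetric core, follows the biosynthetic logic, and raises no orientation question. O-benzylation of A5 would give 14 in far fewer steps than steps 1–5. In step count this road is clearly better, and because the core of the target is symmetric, the unsymmetrical construction of the chosen plan is not needed for its own sake.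
- Weak points: arylpyruvate enolates prefer aldol addition to the ketone carbonyl, the most electrophilic site present, which leads to lactone dimers and not to the carbocycle. Nothing in A4 steers it toward twofold Claisen acylation.
- Comparison: the chosen plan sets against this brevity a ring synthesis in which each C–C bond comes from a programmed organometallic event between two separately made, stable partners, with an independent cross-coupling entry to 14 in reserve.

**Alternative 3:** The cut is C1–C2 of the central ring. The alkenyllithium A6, [2-benzyloxy-1-(4-benzyloxyphenyl)ethenyl]lithium with lithium cis to the benzyloxy group, would add to the more electrophilic carbonyl of cyclobutenedione 6, and the alkoxide would be benzoylated to the cyclobutenone A7. On heating, A7 would open to a dienylketene, whose ketene carbon bonds to the benzyloxy-bearing alkene carbon. Tautomerization would give A8, which is the same compound as 16.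
- Merits: the ring emerges with O1 free and O4 already benzoylated, so the non-selective monobenzoylation of step 7 disappears. In this respect the road is better than the chosen plan, and it shares compound 6 with it.
- Weak points: A6 must be made with defined geometry and is prone to β-elimination of benzyloxide. A hindered tertiary alkoxide has to be benzoylated. The resulting tertiary, doubly allylic benzoate must survive the thermolysis without ionizing or shifting its acyl group.
- Comparison: the chosen plan sets against the built-in differentiation a partner (10) made from an ester in one flask, a ring closure at moderate temperature, and a symmetric intermediate (14) with a second entry. Its price is one monoacylation of a symmetric diol, backed by a deacylative fallback.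

Key step: step 4

Remark on the chemistry: the side-chain stereocenter is read as R and is carried unchanged from commercial (R)-3-hydroxybutanoic acid; no step breaks a bond to it.

## Route

Step 1
Reactants: 1 squaric acid
Product: 2 dibenzyl squarate [3,4-bis(benzyloxy)cyclobut-3-ene-1,2-dione]
Conditions: BnOH (4 equiv), toluene, reflux, Dean–Stark trap
Reagents that add atoms: benzyl alcohol, OCc1ccccc1
Why: Azeotropic esterification of the strongly acidic vinylogous diacid, which catalyses its own reaction; removal of water drives it to the diester, as in the standard preparation of dialkyl squarates.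

Step 2
Reactants: 3 1-benzyloxy-4-bromobenzene; 2 dibenzyl squarate
Product: 6 3-benzyloxy-4-(4-benzyloxyphenyl)cyclobut-3-ene-1,2-dione, via aryllithium 4 (not isolated), via hydroxycyclobutenone adduct 5 (not isolated)
Conditions: n-BuLi, THF, −78 °C; 2, −78 °C; aq. NH4Cl; crude in CH2Cl2, 12 M HCl (cat.), 25 °C
Reagents that add atoms: water, O
Why: Bromine–lithium exchange and 1,2-addition of the aryllithium to one squarate carbonyl give carbinol 5. Acid ionizes the tertiary hydroxyl, water adds to the oxocarbenium ion at the neighbouring carbon, and benzyl alcohol is lost (the standard squarate-to-cyclobutenedione sequence).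

Step 3
Reactants: 7 ethyl 4-benzyloxybenzoate
Product: 10 {[(4-benzyloxyphenyl)ethynyl]oxy}triisopropylsilane, via lithium dibromoenolate 8 (not isolated), via lithium ynolate 9 (not isolated)
Conditions: CH2Br2, LiTMP (lithium 2,2,6,6-tetramethylpiperidide), THF, −78 °C; 7; LiN(SiMe3)2, then n-BuLi, −78 to 25 °C; TIPSCl, 0 to 25 °C
Reagents that add atoms: dibromomethane, BrCBr; triisopropylsilyl chloride, CC(C)[Si](Cl)(C(C)C)C(C)C
Why: Kowalski ester homologation: dibromomethyllithium adds to the ester, enolate 8 undergoes bromine–lithium exchange, and the carbenoid rearranges by 1,2-aryl shift to ynolate 9. A bulky silyl chloride then silylates the ynolate on oxygen and not on carbon.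

Step 4
Reactants: 6 3-benzyloxy-4-(4-benzyloxyphenyl)cyclobut-3-ene-1,2-dione; 10 {[(4-benzyloxyphenyl)ethynyl]oxy}triisopropylsilane
Product: 12 2-benzyloxy-3,6-bis(4-benzyloxyphenyl)-5-(triisopropylsilyloxy)-1,4-benzoquinone, via maleoylcobalt complex 11 (not isolated)
Conditions: CoCl(PPh3)3 (1.1 equiv), toluene, 25–50 °C; AgBF4 (1.1 equiv), MeCN, 25 °C; then 10 (1.3 equiv), 25–70 °C
Reagents that add atoms: none
Why: Proposed new method: monovalent cobalt should add oxidatively across the strained bond between the two carbonyl carbons of 6 to give the five-membered maleoyl chelate 11 of trivalent cobalt; AgBF4 then removes chloride, alkyne 10 takes the free site, one acyl group migrates onto the bound alkyne to give a seven-membered cobaltacycle, and reductive elimination forms the second C–C bond. The closest known reaction type is the quinone synthesis from cyclobutenedione-derived maleoylcobalt complexes and simple terminal or internal alkynes under the same silver activation; a silyl ynol ether has not served as the alkyne and its orientation is unexplored. The carbocycle closes as a six-membered ring by reductive elimination of an acyl–vinyl pair from the seven-membered metallacycle, a formal [4+2] union that forms C4–C5 and C6–C1 and creates no stereocenter. The step needs head-to-tail orientation, that is 2,5- and not 2,6-dioxygenation. Two substrate features should secure it: the acyl carbon next to the benzyloxy-bearing carbon (C1) is the more electrophilic because the other acyl group (C4) is a vinylogous ester carbonyl, and the ynol ether, once bound to the cationic metal, is nucleophilic at its aryl-bearing carbon (C6) and oxocarbenium-like at its siloxy-bearing carbon (C5). Whether the first bond is viewed as attack of C6 on C1 or as migration of the more electron-rich acyl carbon C4 to C5, the pairing is the same. Silver is consumed as AgCl before 10 is added so that free silver ion cannot start ketenium chemistry of the siloxyalkyne, and the triisopropylsilyl group is chosen for its resistance to the Lewis-acidic medium.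

Step 5
Reactants: 12 2-benzyloxy-3,6-bis(4-benzyloxyphenyl)-5-(triisopropylsilyloxy)-1,4-benzoquinone
Product: 14 2,5-bis(benzyloxy)-3,6-bis(4-benzyloxyphenyl)-1,4-benzoquinone, via cesium quinonolate 13 (not isolated)
Conditions: CsF, BnBr, DMF, 0 to 25 °C
Reagents that add atoms: benzyl bromide, BrCc1ccccc1
Why: Fluoride cleaves the Si–O bond of the silyl vinylogous ester and the resulting vinylogous carboxylate 13 is O-alkylated by benzyl bromide (carboxylate-type SN2 alkylation). Any material desilylated during step 4 converges here.

Step 6
Reactants: 14 2,5-bis(benzyloxy)-3,6-bis(4-benzyloxyphenyl)-1,4-benzoquinone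
Product: 15 2,5-bis(benzyloxy)-3,6-bis(4-benzyloxyphenyl)benzene-1,4-diol
Conditions: Na2S2O4, THF–H2O, 25 °C, argon; used crude
Reagents that add atoms: none
Why: Two-electron reduction of a quinone to its hydroquinone by dithionite; benzyl ethers are inert, and the air-sensitive product is carried on directly under argon.

Step 7
Reactants: 15 2,5-bis(benzyloxy)-3,6-bis(4-benzyloxyphenyl)benzene-1,4-diol
Product: 16 2,5-bis(benzyloxy)-3,6-bis(4-benzyloxyphenyl)-4-hydroxyphenyl benzoate
Conditions: BzCl (1.0 equiv), Et3N, DMAP (cat.), CH2Cl2, −40 to 0 °C
Reagents that add atoms: benzoyl chloride, O=C(Cl)c1ccccc1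
Why: DMAP-catalysed acylation of a phenol with an acyl chloride; the two hydroxyls of 15 are equivalent, so only one monoester can form, and the first benzoate makes the para hydroxyl slightly less nucleophilic. The distribution should be at worst statistical, with unreacted 15 and the dibenzoate separable and recyclable.

Step 8
Reactants: 17 (R)-3-hydroxybutanoic acid
Product: 18 (R)-3-acetoxybutanoic acid
Conditions: AcCl, CH2Cl2, 0 to 25 °C; then H2O
Reagents that add atoms: acetyl chloride, CC(=O)Cl
Why: O-acetylation of the secondary alcohol under acidic, base-free conditions, with aqueous work-up cleaving any mixed anhydride; no bond to the stereocenter is broken, so the R configuration is retained.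

Step 9
Reactants: 16 2,5-bis(benzyloxy)-3,6-bis(4-benzyloxyphenyl)-4-hydroxyphenyl benzoate; 18 (R)-3-acetoxybutanoic acid
Product: 19 4-benzoyloxy-2,5-bis(benzyloxy)-3,6-bis(4-benzyloxyphenyl)phenyl (R)-3-acetoxybutanoate
Conditions: DCC, DMAP (cat.), CH2Cl2, 0 to 25 °C
Reagents that add atoms: none
Why: Steglich esterification, in which the acylpyridinium intermediate reaches the hindered phenol. Only catalytic DMAP at low temperature is used so that loss of acetate from the activated acid or the aryl ester is not promoted; the stereocenter is not involved.

Step 10
Reactants: 19 tetra-O-benzyl derivative of the target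
Product: 20 target
Conditions: H2 (1 atm), Pd/C, EtOAc, 25 °C
Reagents that add atoms: none
Why: Heterogeneous hydrogenolysis of four aryl benzyl ethers under neutral conditions; aryl benzoate, aryl alkanoate and alkyl acetate are inert. The aprotic solvent excludes transesterification and acyl migration, and the stereocenter is untouched.

## Compound list

1 | squaric acid (3,4-dihydroxycyclobut-3-ene-1,2-dione) | O=C1C(O)=C(O)C1=O | starting material
2 | dibenzyl squarate [3,4-bis(benzyloxy)cyclobut-3-ene-1,2-dione] | O=C1C(=O)C(OCc2ccccc2)=C1OCc1ccccc1 | intermediate
3 | 1-benzyloxy-4-bromobenzene | Brc1ccc(OCc2ccccc2)cc1 | starting material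
4 | (4-benzyloxyphenyl)lithium | [Li]c1ccc(OCc2ccccc2)cc1 | intermediate (not isolated)
5 | 2,3-bis(benzyloxy)-4-(4-benzyloxyphenyl)-4-hydroxycyclobut-2-en-1-one (racemic) | O=C1C(OCc2ccccc2)=C(OCc2ccccc2)C1(O)c1ccc(OCc2ccccc2)cc1 | intermediate (not isolated)
6 | 3-benzyloxy-4-(4-benzyloxyphenyl)cyclobut-3-ene-1,2-dione | O=C1C(=O)C(OCc2ccccc2)=C1c1ccc(OCc2ccccc2)cc1 | intermediate
7 | ethyl 4-benzyloxybenzoate | CCOC(=O)c1ccc(OCc2ccccc2)cc1 | starting material
8 | lithium 1-(4-benzyloxyphenyl)-2,2-dibromoethenolate | [Li+].[O-]C(=C(Br)Br)c1ccc(OCc2ccccc2)cc1 | intermediate (not isolated)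
9 | lithium 2-(4-benzyloxyphenyl)ethynolate | [Li+].[O-]C#Cc1ccc(OCc2ccccc2)cc1 | intermediate (not isolated)
10 | {[(4-benzyloxyphenyl)ethynyl]oxy}triisopropylsilane | CC(C)[Si](C(C)C)(C(C)C)OC#Cc1ccc(OCc2ccccc2)cc1 | intermediate
11 | chlorobis(triphenylphosphine)cobalt chelate of the 2-benzyloxy-3-(4-benzyloxyphenyl)but-2-ene-1,4-dioyl (maleoyl) ligand, trivalent cobalt, CoCl(PPh3)2[C(O)C(OBn)=C(Ar)C(O)], drawn with charge-separated Co–P bonds | O=C1C(OCc2ccccc2)=C(c2ccc(OCc3ccccc3)cc2)C(=O)[Co-2]1(Cl)([P+](c1ccccc1)(c1ccccc1)c1ccccc1)[P+](c1ccccc1)(c1ccccc1)c1ccccc1 | intermediate (not isolated)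
12 | 2-benzyloxy-3,6-bis(4-benzyloxyphenyl)-5-(triisopropylsilyloxy)-1,4-benzoquinone | O=C1C(OCc2ccccc2)=C(c2ccc(OCc3ccccc3)cc2)C(=O)C(O[Si](C(C)C)(C(C)C)C(C)C)=C1c1ccc(OCc2ccccc2)cc1 | intermediate
13 | cesium 4-benzyloxy-2,5-bis(4-benzyloxyphenyl)-3,6-dioxocyclohexa-1,4-dien-1-olate | [Cs+].[O-]C1=C(c2ccc(OCc3ccccc3)cc2)C(=O)C(OCc2ccccc2)=C(c2ccc(OCc3ccccc3)cc2)C1=O | intermediate (not isolated)
14 | 2,5-bis(benzyloxy)-3,6-bis(4-benzyloxyphenyl)-1,4-benzoquinone | O=C1C(OCc2ccccc2)=C(c2ccc(OCc3ccccc3)cc2)C(=O)C(OCc2ccccc2)=C1c1ccc(OCc2ccccc2)cc1 | intermediate
15 | 2,5-bis(benzyloxy)-3,6-bis(4-benzyloxyphenyl)benzene-1,4-diol | Oc1c(OCc2ccccc2)c(-c2ccc(OCc3ccccc3)cc2)c(O)c(OCc2ccccc2)c1-c1ccc(OCc2ccccc2)cc1 | intermediate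
16 | 2,5-bis(benzyloxy)-3,6-bis(4-benzyloxyphenyl)-4-hydroxyphenyl benzoate | O=C(Oc1c(OCc2ccccc2)c(-c2ccc(OCc3ccccc3)cc2)c(O)c(OCc2ccccc2)c1-c1ccc(OCc2ccccc2)cc1)c1ccccc1 | intermediate
17 | (R)-3-hydroxybutanoic acid | C[C@@H](O)CC(=O)O | starting material
18 | (R)-3-acetoxybutanoic acid | CC(=O)O[C@H](C)CC(=O)O | intermediate
19 | 4-benzoyloxy-2,5-bis(benzyloxy)-3,6-bis(4-benzyloxyphenyl)phenyl (R)-3-acetoxybutanoate | CC(=O)O[C@H](C)CC(=O)Oc1c(OCc2ccccc2)c(-c2ccc(OCc3ccccc3)cc2)c(OC(=O)c2ccccc2)c(OCc2ccccc2)c1-c1ccc(OCc2ccccc2)cc1 | intermediate
20 | target | CC(=O)O[C@H](C)CC(=O)Oc1c(O)c(-c2ccc(O)cc2)c(OC(=O)c2ccccc2)c(O)c1-c1ccc(O)cc1 | target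

## Step count and risks

Total step count: 10. Longest linear sequence: 8 steps (steps 1, 2, 4, 5, 6, 7, 9, 10); steps 3 and 8 are one-step side branches.

**Step 4 (key step, proposed new method).**
- What may go wrong: mispairing of the two unsymmetrical partners. The two acyl carbons of 11 differ only moderately in electrophilicity, and an oxophilic cation bound to the vinylogous ester carbonyl could reverse their order, giving head-to-head orientation. The cationic metal could also consume 10 by oligomerization or protodesilylation before insertion.
- Fallback (known chemistry): it sets out from bromide 3 and returns at quinone 14, replacing steps 1–5. Bromine–lithium exchange of 3, quenching with B(OiPr)3 and aqueous acid give (4-benzyloxyphenyl)boronic acid F1. Commercial bromanilic acid is O-benzylated through its silver salt (Ag2O, benzyl bromide) to 2,5-bis(benzyloxy)-3,6-dibromo-1,4-benzoquinone F2. Twofold Suzuki–Miyaura coupling of F2 with F1 (Pd(PPh3)4, zerovalent palladium, K3PO4, dioxane) gives 14. The halide pattern then fixes the position of every substituent and no orientation question arises.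

**Step 7.**
- What may go wrong: over-acylation alongside incomplete conversion, because the second hydroxyl is only slightly deactivated by the first benzoate, and reoxidation of the electron-rich hydroquinone to 14 under basic conditions.
- Fallback: it sets out from 15 and returns at 16. Exhaustive benzoylation (excess benzoyl chloride, pyridine) gives the air-stable 2,5-bis(benzyloxy)-3,6-bis(4-benzyloxyphenyl)-1,4-phenylene dibenzoate F3. One equivalent of NaOMe in THF–MeOH at low temperature then removes one benzoyl group. The first cleavage leaves a phenoxide whose para ester would have to expel a dianion, so the second cleavage is slowed for an electronic reason that monoacylation lacks.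

**Step 9.**
- What may go wrong: loss of acetate by base-induced β-elimination from the activated acid or from the aryl ester, giving a crotonate, and slow acylation of the hindered phenol with rearrangement of the activated acid to an unreactive N-acylurea.
- Fallback: it sets out from acid 17 and phenol 16 and returns at 19, with the acetyl group introduced after the esterification. Silylation of 17 (TBSCl, imidazole, DMF) gives tert-butyldimethylsilyl (R)-3-(tert-butyldimethylsilyloxy)butanoate F4. Selective hydrolysis of its silyl ester (K2CO3, MeOH–H2O) gives (R)-3-(tert-butyldimethylsilyloxy)butanoic acid F5, whose β-substituent is a poor leaving group. Coupling with 16 (DCC, DMAP) gives 4-benzoyloxy-2,5-bis(benzyloxy)-3,6-bis(4-benzyloxyphenyl)phenyl (R)-3-(tert-butyldimethylsilyloxy)butanoate F6. Acidic desilylation (HF·pyridine, THF) gives 4-benzoyloxy-2,5-bis(benzyloxy)-3,6-bis(4-benzyloxyphenyl)phenyl (R)-3-hydroxybutanoate F7. Acetylation (Ac2O, pyridine), with no free phenol present, gives 19.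

**Step 3.**
- What may go wrong: deprotonation of the benzylic ether position by excess alkyllithium during warming, followed by Wittig rearrangement; incomplete carbenoid rearrangement; and silylation of the ynolate on carbon.
- Fallback: it sets out from bromide 3 and returns at 10 through ynolate 9. Sonogashira coupling of 3 with trimethylsilylacetylene (PdCl2(PPh3)2, divalent palladium, CuI, Et3N) gives {[4-(benzyloxy)phenyl]ethynyl}trimethylsilane F8. Methanolysis (K2CO3, MeOH) gives 1-benzyloxy-4-ethynylbenzene F9. Deprotonation of F9 with LiN(SiMe3)2 and oxidation of the acetylide with lithium tert-butyl peroxide at −78 °C give 9, which is silylated on oxygen with triisopropylsilyl triflate to 10.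

## Further compounds

F1 | step 4 | (4-benzyloxyphenyl)boronic acid | OB(O)c1ccc(OCc2ccccc2)cc1
F2 | step 4 | 2,5-bis(benzyloxy)-3,6-dibromo-1,4-benzoquinone | O=C1C(Br)=C(OCc2ccccc2)C(=O)C(Br)=C1OCc1ccccc1
F3 | step 7 | 2,5-bis(benzyloxy)-3,6-bis(4-benzyloxyphenyl)-1,4-phenylene dibenzoate | O=C(Oc1c(OCc2ccccc2)c(-c2ccc(OCc3ccccc3)cc2)c(OC(=O)c2ccccc2)c(OCc2ccccc2)c1-c1ccc(OCc2ccccc2)cc1)c1ccccc1
F4 | step 9 | tert-butyldimethylsilyl (R)-3-(tert-butyldimethylsilyloxy)butanoate | C[C@@H](O[Si](C)(C)C(C)(C)C)CC(=O)O[Si](C)(C)C(C)(C)C
F5 | step 9 | (R)-3-(tert-butyldimethylsilyloxy)butanoic acid | C[C@@H](O[Si](C)(C)C(C)(C)C)CC(=O)O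
F6 | step 9 | 4-benzoyloxy-2,5-bis(benzyloxy)-3,6-bis(4-benzyloxyphenyl)phenyl (R)-3-(tert-butyldimethylsilyloxy)butanoate | C[C@@H](O[Si](C)(C)C(C)(C)C)CC(=O)Oc1c(OCc2ccccc2)c(-c2ccc(OCc3ccccc3)cc2)c(OC(=O)c2ccccc2)c(OCc2ccccc2)c1-c1ccc(OCc2ccccc2)cc1
F7 | step 9 | 4-benzoyloxy-2,5-bis(benzyloxy)-3,6-bis(4-benzyloxyphenyl)phenyl (R)-3-hydroxybutanoate | C[C@@H](O)CC(=O)Oc1c(OCc2ccccc2)c(-c2ccc(OCc3ccccc3)cc2)c(OC(=O)c2ccccc2)c(OCc2ccccc2)c1-c1ccc(OCc2ccccc2)cc1
F8 | step 3 | {[4-(benzyloxy)phenyl]ethynyl}trimethylsilane | C[Si](C)(C)C#Cc1ccc(OCc2ccccc2)cc1
F9 | step 3 | 1-benzyloxy-4-ethynylbenzene | C#Cc1ccc(OCc2ccccc2)cc1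
A1 | alternative 1 | (R)-3-acetoxy-1-diazobutan-2-one | CC(=O)O[C@H](C)C(=O)C=[N+]=[N-]
A2 | alternative 1 | (R)-3-acetoxybut-1-en-1-one (ketene) | CC(=O)O[C@H](C)C=C=O
A3 | alternative 1 | tetra-O-benzyl derivative of the target (identical with 19) | CC(=O)O[C@H](C)CC(=O)Oc1c(OCc2ccccc2)c(-c2ccc(OCc3ccccc3)cc2)c(OC(=O)c2ccccc2)c(OCc2ccccc2)c1-c1ccc(OCc2ccccc2)cc1
A4 | alternative 2 | methyl 3-(4-benzyloxyphenyl)-2-oxopropanoate | COC(=O)C(=O)Cc1ccc(OCc2ccccc2)cc1
A5 | alternative 2 | 2,5-dihydroxy-3,6-bis(4-benzyloxyphenyl)-1,4-benzoquinone | O=C1C(O)=C(c2ccc(OCc3ccccc3)cc2)C(=O)C(O)=C1c1ccc(OCc2ccccc2)cc1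
A6 | alternative 3 | [2-benzyloxy-1-(4-benzyloxyphenyl)ethenyl]lithium, lithium cis to the benzyloxy group | [Li]/C(=C\OCc1ccccc1)c1ccc(OCc2ccccc2)cc1
A7 | alternative 3 | 4-benzoyloxy-3-benzyloxy-4-[2-benzyloxy-1-(4-benzyloxyphenyl)ethenyl]-2-(4-benzyloxyphenyl)cyclobut-2-en-1-one (racemic) | O=C1C(c2ccc(OCc3ccccc3)cc2)=C(OCc2ccccc2)C1(OC(=O)c1ccccc1)/C(=C\OCc1ccccc1)c1ccc(OCc2ccccc2)cc1
A8 | alternative 3 | 2,5-bis(benzyloxy)-3,6-bis(4-benzyloxyphenyl)-4-hydroxyphenyl benzoate (identical with 16) | O=C(Oc1c(OCc2ccccc2)c(-c2ccc(OCc3ccccc3)cc2)c(O)c(OCc2ccccc2)c1-c1ccc(OCc2ccccc2)cc1)c1ccccc1
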